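**Plan**

- Cuts: (1) the aryl ether O–CH2 bond; (2) the bond from the ring to that CH2, which reveals a cyclopentanone at the carbon carrying CH2OAr; (3) the angular methyl; (4) together, the ring bonds CH2–CH(CH3) and CH(isobutenyl)–C(quaternary).
- Enabling feature: in the cyclopentane, the adjacent CH2 and CH(CH=CMe2) carbons are the terminal double bond of 4-methylpenta-1,3-diene. Their two ring neighbours flank the CH2OAr-bearing carbon; with that carbon as a carbonyl they are the α and α' carbons of one ketone, so a (3+2) union of diene and ketone closes the ring.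
- Forward: β-keto ester (temporary ester on the future CH(CH3) carbon) → α-bromide → one-flask palladium radical/π-allyl annulation with the diene (cyclopentanone) → methylation (quaternary carbon) → ester removal → enol triflate and CO homologation → reduction → Mitsunobu → saponification.
- Stereochemistry: the isobutenyl-bearing carbon comes from the chiral palladium catalyst in the annulation; the quaternary carbon from alkylation anti to isobutenyl; the ring methyl from hydride delivery anti to the isobutenyl/propanoate face; the CH2O-bearing carbon from base equilibration of the aldehyde.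

Key step: step 3

Remark: the sense of induction of the BINAP–palladium catalyst in step 3 cannot be predicted with certainty; BINAP stands for whichever ligand antipode gives the S configuration at the isobutenyl-bearing carbon.

**Route**

Step 1
Reactants: 1 methyl propanoate; 2 methyl 5-chloro-5-oxopentanoate
Product: 3 dimethyl 2-methyl-3-oxoheptanedioate (racemic)
Conditions: LiN(i-Pr)2 (2.1 equiv), THF, −78 °C; then 2, −78 to 0 °C; aq NH4Cl
Reagents that add atoms: none
Why: Crossed Claisen-type C-acylation of the lithium ester enolate by the acid chloride (the second equivalent of enolate deprotonates the β-keto ester as it forms); the new stereocentre is racemic and of no consequence because it is destroyed later.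

Step 2
Reactants: 3 dimethyl 2-methyl-3-oxoheptanedioate
Product: 4 dimethyl 2-bromo-2-methyl-3-oxoheptanedioate (racemic)
Conditions: NBS (1.05 equiv), Mg(ClO4)2 (10 mol %), MeCN, 25 °C
Reagents that add atoms: N-bromosuccinimide, O=C1CCC(=O)N1Br
Why: Electrophilic α-bromination of the enol of a 2-substituted β-keto ester should occur only at the doubly activated carbon; the bromide is racemic and its configuration is lost in the radical step.

Step 3
Reactants: 4 dimethyl 2-bromo-2-methyl-3-oxoheptanedioate; 5 4-methylpenta-1,3-diene
Product: 7 methyl (4S)-3-(3-methoxy-3-oxopropyl)-1-methyl-4-(2-methylprop-1-en-1-yl)-2-oxocyclopentane-1-carboxylate (epimeric at C1 and C3), via allylic bromide 6 (not isolated)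
Conditions: Pd2(dba)3 (2.5 mol %), BINAP (6 mol %; ligand antipode chosen for the (4S) product), 5 (3 equiv), THF, blue LEDs, 25 °C; then LiOt-Bu (1.2 equiv), 0 to 25 °C
Reagents that add atoms: none
Why: Proposed new method: photoexcited zerovalent palladium reduces the tertiary C–Br bond of 4, the electrophilic captodative radical adds to the unsubstituted CH2 terminus of 5 (first new bond) and the resulting 1,1-dimethylallyl radical is captured by monovalent palladium bromide as a π-allylpalladium bromide that rests as allylic bromide 6; LiOt-Bu then forms the only possible ketone enolate (the ester-bearing α-carbon has become quaternary), whose α-carbon attacks the CH terminus of the π-allyl unit (second new bond) and returns zerovalent palladium. The closest known reaction types are the visible-light palladium-catalysed 1,2-carbofunctionalisation of 1,3-dienes by alkyl bromides through radical/π-allyl crossover, the Kharasch addition of α-bromo-β-dicarbonyl compounds to dienes, the Tsuji–Trost allylation of lithium ketone enolates with BINAP–palladium catalysts and the palladium-catalysed 1,3-O-to-C shift that turns 5-vinyl-2-alkylidenetetrahydrofurans into 3-vinylcyclopentanones. The cyclopentanone closes by 5-(enolendo)-exo attack on the nearer allyl terminus, which the long palladium–allyl contact should tolerate, while closure at the CMe2 terminus would need a 7-membered ring and kinetic O-allylation is reversible under the catalyst. The isobutenyl-bearing carbon is the only stereocentre that must be right; it is set in the enolate/π-allyl bond formation under control of the BINAP-bound palladium after the allyl faces have equilibrated through the CMe2 terminus, so that all stereoisomers of 6 should converge on one configuration there. The ester-bearing quaternary carbon and the enolisable carbon next to the ketone arise as mixtures, which is harmless because the former is removed in steps 5 and 6 and the latter is reset in step 4. The step needs regioselective radical addition (secured by the unsubstituted diene terminus and allyl stabilisation), a single enolisation site (secured by the quaternary α-carbon) and ionisation by palladium that outruns uncatalysed closure (secured by the highly ionisable allylic bromide).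

Step 4
Reactants: 7 methyl (4S)-3-(3-methoxy-3-oxopropyl)-1-methyl-4-(2-methylprop-1-en-1-yl)-2-oxocyclopentane-1-carboxylate
Product: 8 methyl (3R,4S)-3-(3-methoxy-3-oxopropyl)-1,3-dimethyl-4-(2-methylprop-1-en-1-yl)-2-oxocyclopentane-1-carboxylate (epimeric at C1)
Conditions: LiN(SiMe3)2 (1.1 equiv), THF, −78 to 0 °C; MeI (3 equiv), DMPU, −40 to 0 °C
Reagents that add atoms: iodomethane, CI
Why: Ketone enolate alkylation: 7 has a single enolisable ketone α-carbon (the amide base spares the esters) and methyl iodide should approach the enolate face anti to the adjacent isobutenyl group, which sets the quaternary centre with methyl trans and the propanoate arm cis to isobutenyl (trans-alkylation of 3-substituted cyclopentanone enolates).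

Step 5
Reactants: 8 methyl (3R,4S)-3-(3-methoxy-3-oxopropyl)-1,3-dimethyl-4-(2-methylprop-1-en-1-yl)-2-oxocyclopentane-1-carboxylate
Product: 9 methyl 3-[(1R,5S)-1,3-dimethyl-5-(2-methylprop-1-en-1-yl)-2-oxocyclopentyl]propanoate (epimeric at C3)
Conditions: LiCl (3 equiv), H2O (2 equiv), DMSO, 150 °C
Reagents that add atoms: none
Why: Krapcho dealkoxycarbonylation: chloride demethylates the activated β-keto ester, CO2 is lost and the enolate is protonated, while the unactivated chain ester should survive; the configuration of the new α-methyl centre does not matter because step 6 flattens it.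

Step 6
Reactants: 9 methyl 3-[(1R,5S)-1,3-dimethyl-5-(2-methylprop-1-en-1-yl)-2-oxocyclopentyl]propanoate
Product: 10 methyl 3-[(1R,5S)-1,3-dimethyl-5-(2-methylprop-1-en-1-yl)-2-(trifluoromethanesulfonyloxy)cyclopent-2-en-1-yl]propanoate
Conditions: KN(SiMe3)2 (1.1 equiv), THF, −78 °C; PhNTf2 (1.2 equiv), −78 to 0 °C
Reagents that add atoms: N-phenylbis(trifluoromethanesulfonimide), O=S(=O)(N(c1ccccc1)S(=O)(=O)C(F)(F)F)C(F)(F)F
Why: Regiospecific enol triflate formation: only the methyl-bearing α-carbon carries a proton, the ketone is more acidic than the ester, and the potassium enolate is O-sulfonylated; no stereocentre is formed.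

Step 7
Reactants: 10 methyl 3-[(1R,5S)-1,3-dimethyl-5-(2-methylprop-1-en-1-yl)-2-(trifluoromethanesulfonyloxy)cyclopent-2-en-1-yl]propanoate
Product: 11 methyl 3-[(1R,5S)-2-formyl-1,3-dimethyl-5-(2-methylprop-1-en-1-yl)cyclopent-2-en-1-yl]propanoate
Conditions: Pd(PPh3)4 (5 mol %), CO (1 atm), Bu3SnH (1.2 equiv, slow addition), LiCl, THF, 50 °C
Reagents that add atoms: carbon monoxide, [C-]#[O+]
Why: Palladium-catalysed reductive carbonylation (formylation) of a vinyl triflate: oxidative addition, CO insertion and hydride transfer from tin to the acylpalladium should give the enal; no stereocentre is formed.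

Step 8
Reactants: 11 methyl 3-[(1R,5S)-2-formyl-1,3-dimethyl-5-(2-methylprop-1-en-1-yl)cyclopent-2-en-1-yl]propanoate
Product: 13 methyl 3-[(1R,2R,3S,5S)-2-(hydroxymethyl)-1,3-dimethyl-5-(2-methylprop-1-en-1-yl)cyclopentyl]propanoate, via saturated aldehyde 12 (not isolated)
Conditions: [(Ph3P)CuH]6 (0.4 equiv), H2O (2 equiv), benzene, 25 °C; aq NH4Cl; then K2CO3, MeOH, 25 °C; then NaBH4, 0 °C
Reagents that add atoms: none
Why: Copper hydride conjugate reduction, then equilibration and borohydride reduction: hydride should add to the β-carbon from the ring face opposite to the isobutenyl group and the propanoate arm (the face of the angular methyl), which places the ring methyl cis to them, K2CO3/MeOH then brings the formyl group trans to that methyl (the thermodynamic epimer), and NaBH4 reduces only the aldehyde.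

Step 9
Reactants: 13 methyl 3-[(1R,2R,3S,5S)-2-(hydroxymethyl)-1,3-dimethyl-5-(2-methylprop-1-en-1-yl)cyclopentyl]propanoate; 14 7-hydroxy-2H-chromen-2-one (umbelliferone)
Product: 15 methyl 3-[(1R,2R,3S,5S)-1,3-dimethyl-5-(2-methylprop-1-en-1-yl)-2-{[(2-oxo-2H-chromen-7-yl)oxy]methyl}cyclopentyl]propanoate
Conditions: 14 (1.2 equiv), PPh3, DIAD, THF, 0 to 25 °C
Reagents that add atoms: none
Why: Mitsunobu etherification of the primary alcohol by the acidic 7-hydroxyl of umbelliferone; no stereocentre is involved.

Step 10
Reactants: 15 methyl 3-[(1R,2R,3S,5S)-1,3-dimethyl-5-(2-methylprop-1-en-1-yl)-2-{[(2-oxo-2H-chromen-7-yl)oxy]methyl}cyclopentyl]propanoate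
Product: 16 ferulsinaic acid, 3-[(1R,2R,3S,5S)-1,3-dimethyl-5-(2-methylprop-1-en-1-yl)-2-{[(2-oxo-2H-chromen-7-yl)oxy]methyl}cyclopentyl]propanoic acid
Conditions: LiOH·H2O (3 equiv), THF/H2O, 25 °C; then 1 M HCl to pH 2
Reagents that add atoms: lithium hydroxide, [Li+].[OH-]
Why: Saponification of the methyl ester; a coumarin lactone opened by hydroxide should reclose on acidification because the cis geometry of the cinnamate is kept, and no stereocentre is epimerisable under these conditions.

**Compound list**

1 | methyl propanoate | CCC(=O)OC | starting material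
2 | methyl 5-chloro-5-oxopentanoate | COC(=O)CCCC(=O)Cl | starting material
3 | dimethyl 2-methyl-3-oxoheptanedioate (racemic) | COC(=O)C(C)C(=O)CCCC(=O)OC | intermediate
4 | dimethyl 2-bromo-2-methyl-3-oxoheptanedioate (racemic) | COC(=O)C(C)(Br)C(=O)CCCC(=O)OC | intermediate
5 | 4-methylpenta-1,3-diene | CC(C)=CC=C | starting material
6 | dimethyl 2-(2-bromo-4-methylpent-3-en-1-yl)-2-methyl-3-oxoheptanedioate (allylic bromide, mixture of stereoisomers, not isolated) | COC(=O)C(C)(CC(Br)C=C(C)C)C(=O)CCCC(=O)OC | intermediate
7 | methyl (4S)-3-(3-methoxy-3-oxopropyl)-1-methyl-4-(2-methylprop-1-en-1-yl)-2-oxocyclopentane-1-carboxylate (epimeric at C1 and C3) | CC(C)=C[C@@H]1CC(C)(C(=O)OC)C(=O)C1CCC(=O)OC | intermediate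
8 | methyl (3R,4S)-3-(3-methoxy-3-oxopropyl)-1,3-dimethyl-4-(2-methylprop-1-en-1-yl)-2-oxocyclopentane-1-carboxylate (epimeric at C1; 3-methyl trans to isobutenyl) | CC(C)=C[C@@H]1CC(C)(C(=O)OC)C(=O)[C@]1(C)CCC(=O)OC | intermediate
9 | methyl 3-[(1R,5S)-1,3-dimethyl-5-(2-methylprop-1-en-1-yl)-2-oxocyclopentyl]propanoate (epimeric at C3) | CC(C)=C[C@@H]1CC(C)C(=O)[C@]1(C)CCC(=O)OC | intermediate
10 | methyl 3-[(1R,5S)-1,3-dimethyl-5-(2-methylprop-1-en-1-yl)-2-(trifluoromethanesulfonyloxy)cyclopent-2-en-1-yl]propanoate | CC(C)=C[C@@H]1CC(C)=C(OS(=O)(=O)C(F)(F)F)[C@]1(C)CCC(=O)OC | intermediate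
11 | methyl 3-[(1R,5S)-2-formyl-1,3-dimethyl-5-(2-methylprop-1-en-1-yl)cyclopent-2-en-1-yl]propanoate | CC(C)=C[C@@H]1CC(C)=C(C=O)[C@]1(C)CCC(=O)OC | intermediate
12 | methyl 3-[(1R,2R,3S,5S)-2-formyl-1,3-dimethyl-5-(2-methylprop-1-en-1-yl)cyclopentyl]propanoate (saturated aldehyde after equilibration, not isolated) | CC(C)=C[C@@H]1C[C@H](C)[C@@H](C=O)[C@]1(C)CCC(=O)OC | intermediate
13 | methyl 3-[(1R,2R,3S,5S)-2-(hydroxymethyl)-1,3-dimethyl-5-(2-methylprop-1-en-1-yl)cyclopentyl]propanoate | CC(C)=C[C@@H]1C[C@H](C)[C@@H](CO)[C@]1(C)CCC(=O)OC | intermediate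
14 | 7-hydroxy-2H-chromen-2-one (umbelliferone) | Oc1ccc2ccc(=O)oc2c1 | starting material
15 | methyl 3-[(1R,2R,3S,5S)-1,3-dimethyl-5-(2-methylprop-1-en-1-yl)-2-{[(2-oxo-2H-chromen-7-yl)oxy]methyl}cyclopentyl]propanoate | CC(C)=C[C@@H]1C[C@H](C)[C@@H](COc2ccc3ccc(=O)oc3c2)[C@]1(C)CCC(=O)OC | intermediate
16 | ferulsinaic acid, 3-[(1R,2R,3S,5S)-1,3-dimethyl-5-(2-methylprop-1-en-1-yl)-2-{[(2-oxo-2H-chromen-7-yl)oxy]methyl}cyclopentyl]propanoic acid | CC(C)=C[C@@H]1C[C@H](C)[C@@H](COc2ccc3ccc(=O)oc3c2)[C@]1(C)CCC(=O)O | target

**Count and risks**

Total step count: 10. Longest linear sequence: 10 steps (from 1 and 2 to 16; 5 and 14 are bought).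

Step 3 (proposed method). What may go wrong: loss of HBr from the bromide or β-hydride loss from the π-allyl intermediate to give open-chain dienes instead of ring closure; O-closure that does not drain to the ketone; uncatalysed background closure or weak facial discrimination that erodes the enantiomeric purity. The fallback uses known chemistry, sets out from 3 and 5 and comes back at 7. Epoxidation of 5 at its trisubstituted double bond (mCPBA, NaHCO3, CH2Cl2, 0 °C) should give 2,2-dimethyl-3-vinyloxirane F1. Tsuji–Trost alkylation of 3 with F1 under neutral conditions (Pd(PPh3)4, THF, 25 °C) should give the 1,4-adduct, tertiary allylic alcohol F2. Methyl chloroformate, pyridine and DMAP should convert it into methyl carbonate F3. Pd2(dba)3 with BINAP (the enantiomer that delivers the (4S) product) in THF at 40 °C should ionise F3; the methoxide released forms the ketone enolate, and the intramolecular asymmetric allylic alkylation should give 7.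

Step 8. What may go wrong: slow hydride transfer to the tetrasubstituted β-carbon, competing 1,2-reduction, or insufficient facial discrimination at the methyl-bearing carbon. The fallback sets out from ketone 9 and comes back at aldehyde 12. A Wittig reaction with Ph3P=CHOMe (from the phosphonium chloride and KN(SiMe3)2, THF, 0 °C; the α-methyl centre equilibrates under these conditions) should give enol ether F4. Hydrolysis with aqueous oxalic acid in THF, then K2CO3 in MeOH, should give 12, which is reduced with NaBH4 as in step 8. Here the ring-methyl configuration rests on the equilibrium of 9 (cis-1,3 to isobutenyl expected to be favoured) and on removal of the minor epimer by chromatography.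

Step 7. What may go wrong: capture of the vinylpalladium by tin hydride before CO insertion (loss of the triflate without homologation), or slow oxidative addition at the hindered triflate. The fallback sets out from triflate 10 and comes back at enal 11. Stille coupling with (tributylstannyl)methanol (Pd(PPh3)4, LiCl, dioxane, 90 °C) should give allylic alcohol F5, which MnO2 in CH2Cl2 should oxidise to 11.

Further compounds
F1 | step 3 | 2,2-dimethyl-3-vinyloxirane (racemic) | CC1(C)OC1C=C
F2 | step 3 | dimethyl 2-[(2E)-4-hydroxy-4-methylpent-2-en-1-yl]-2-methyl-3-oxoheptanedioate (racemic) | COC(=O)C(C)(C/C=C/C(C)(C)O)C(=O)CCCC(=O)OC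
F3 | step 3 | dimethyl 2-[(2E)-4-(methoxycarbonyloxy)-4-methylpent-2-en-1-yl]-2-methyl-3-oxoheptanedioate (racemic) | COC(=O)OC(C)(C)/C=C/CC(C)(C(=O)OC)C(=O)CCCC(=O)OC
F4 | step 8 | methyl 3-[(1R,5S)-2-(methoxymethylidene)-1,3-dimethyl-5-(2-methylprop-1-en-1-yl)cyclopentyl]propanoate (epimeric at C3, E/Z mixture) | CC(C)=C[C@@H]1CC(C)C(=COC)[C@]1(C)CCC(=O)OC
F5 | step 7 | methyl 3-[(1R,5S)-2-(hydroxymethyl)-1,3-dimethyl-5-(2-methylprop-1-en-1-yl)cyclopent-2-en-1-yl]propanoate | CC(C)=C[C@@H]1CC(C)=C(CO)[C@]1(C)CCC(=O)OC
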